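**Plan**

1. Numbering (germacrane): ring C1–C10; lactone C6–O–C12(=O)–C11=C7; C13 on C11, C14 on C10, C15 on C4.
2. Retrosynthesis cuts the C8 ester, the oxirane C–O bonds at C1/C10 and C4/C5, then the ring bond C5–C6, then C7=C11 and O6–C12 of the butenolide, then C8–C9, C1=C10 and C3–C4 of the chain.
3. Forward: the chain I–C5=C4(C15)–C3–C2–C1=C10(C14)–C9 is made first and joined at C9 to a C6–C7–C8 dihydroxyacetone unit. The butenolide is then closed by olefination, the ten-membered ring by palladium-catalysed γ-vinylation, and the oxiranes come last.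
4. Enabling feature: C6 is the acidic γ-carbon of the butenolide ring (O–C12(=O)–C11=C7–C6) and is bonded to C5, an alkene carbon of the ten-membered ring. The α-carbon C11 is fully substituted (C13), so the dienolate can be vinylated only at C6.
5. Stereochemistry: C8 from SAMP-hydrazone alkylation; C6 from the ring closure under control of C8; Z-C4=C5 from syn-carbocupration and E-C1=C10 from a stabilised ylide. The C1/C10 oxirane comes from outer-face attack, the C4/C5 oxirane from delivery by the C8 hydroxyl, and the glycidate from (R)-2-methylglycidol.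

Key step: step 15

Assumption: in 27–30 the ten-membered ring is taken to hold H-6 and H-8 in the planes of the C4=C5 and C7=C11 alkenes (allylic 1,3-strain), so that C5 and C9 leave the lactone on opposite faces; on this conformer the outer face of C1=C10 leads to the (1R,10R)-oxide and the C8 oxygen lies over the face of C4=C5 that leads to the (4R,5S)-oxide.

**Route**

Step 1
Reactants: 1 2-(2-bromoethyl)-1,3-dioxolane; 2 propyne
Product: 5 2-[(3Z)-4-iodo-3-methylbut-3-en-1-yl]-1,3-dioxolane, via Grignard reagent 3 (not isolated), via alkenylcopper 4 (not isolated)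
Conditions: Mg, THF, 25 °C; CuBr·SMe2, Et2O/Me2S, −45 °C; propyne, −25 °C; I2, THF, −78 → 0 °C
Reagents that add atoms: iodine, [I][I]
Why: Normant carbocupration adds the alkylcopper syn across propyne with copper on the terminal carbon, so the alkyl chain (C3) and copper are cis, and iodinolysis with retention should give the (Z)-C4=C5 iodide.

Step 2
Reactants: 5 2-[(3Z)-4-iodo-3-methylbut-3-en-1-yl]-1,3-dioxolane
Product: 6 (4Z)-5-iodo-4-methylpent-4-enal
Conditions: 1 M HCl, THF, 40 °C
Reagents that add atoms: water, O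
Why: Acid-catalysed acetal hydrolysis frees the C1 aldehyde while the vinyl iodide is inert to aqueous acid.

Step 3
Reactants: 6 (4Z)-5-iodo-4-methylpent-4-enal; 7 ethyl 2-(triphenylphosphoranylidene)propanoate
Product: 8 ethyl (2E,6Z)-7-iodo-2,6-dimethylhepta-2,6-dienoate
Conditions: CH2Cl2, 25 °C
Reagents that add atoms: none
Why: Wittig olefination with an ester-stabilised α-methyl ylide is reliably E-selective and should set the C1=C10 geometry.

Step 4
Reactants: 8 ethyl (2E,6Z)-7-iodo-2,6-dimethylhepta-2,6-dienoate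
Product: 9 (2E,6Z)-7-iodo-2,6-dimethylhepta-2,6-dien-1-ol
Conditions: i-Bu2AlH, CH2Cl2, −78 °C
Reagents that add atoms: none
Why: Aluminium hydride 1,2-reduction of an enoate gives the allylic alcohol without touching the alkenes or the vinyl iodide.

Step 5
Reactants: 9 (2E,6Z)-7-iodo-2,6-dimethylhepta-2,6-dien-1-ol
Product: 10 (1Z,5E)-7-bromo-1-iodo-2,6-dimethylhepta-1,5-diene
Conditions: CBr4, PPh3, CH2Cl2, −20 → 0 °C
Reagents that add atoms: tetrabromomethane, BrC(Br)(Br)Br
Why: Appel bromination converts the primary allylic alcohol into the C9 bromide under neutral conditions without allylic transposition.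

Step 6
Reactants: 11 2,2-dimethyl-1,3-dioxan-5-one; 12 (2S)-2-(methoxymethyl)pyrrolidin-1-amine (SAMP)
Product: 13 (2S)-N-(2,2-dimethyl-1,3-dioxan-5-ylidene)-2-(methoxymethyl)pyrrolidin-1-amine
Conditions: cyclohexane, 4 Å molecular sieves, reflux
Reagents that add atoms: none
Why: Hydrazone condensation of the protected dihydroxyacetone (C6–C7–C8) with the chiral hydrazine is driven by removal of water.

Step 7
Reactants: 13 (2S)-N-(2,2-dimethyl-1,3-dioxan-5-ylidene)-2-(methoxymethyl)pyrrolidin-1-amine; 10 (1Z,5E)-7-bromo-1-iodo-2,6-dimethylhepta-1,5-diene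
Product: 15 (2S)-N-{(4S)-4-[(2E,6Z)-7-iodo-2,6-dimethylhepta-2,6-dien-1-yl]-2,2-dimethyl-1,3-dioxan-5-ylidene}-2-(methoxymethyl)pyrrolidin-1-amine, via lithium azaenolate 14 (not isolated)
Conditions: t-BuLi (1.0 equiv), THF, −78 °C; then 10, −100 → 25 °C
Reagents that add atoms: none
Why: Enders SAMP-hydrazone alkylation: the lithium azaenolate, chelated by the methoxymethyl arm, is attacked by the primary allylic bromide (SN2) on its open face, which by the established sense of this auxiliary should set C8 as (S).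

Step 8
Reactants: 15 the alkylated SAMP hydrazone
Product: 16 (4S)-4-[(2E,6Z)-7-iodo-2,6-dimethylhepta-2,6-dien-1-yl]-2,2-dimethyl-1,3-dioxan-5-one
Conditions: sat. aq. oxalic acid, Et2O, 25 °C
Reagents that add atoms: water, O
Why: Mild two-phase acid hydrolysis of the hydrazone regenerates the ketone and leaves the acetonide and the α-stereocentre untouched, with the auxiliary recoverable.

Step 9
Reactants: 16 (4S)-4-[(2E,6Z)-7-iodo-2,6-dimethylhepta-2,6-dien-1-yl]-2,2-dimethyl-1,3-dioxan-5-one
Product: 17 (3S,5E,9Z)-1,3-dihydroxy-10-iodo-5,9-dimethyldeca-5,9-dien-2-one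
Conditions: AcOH/H2O/THF, 40 °C; used directly
Reagents that add atoms: none
Why: Acid-catalysed acetonide hydrolysis in buffered aqueous acetic acid frees the primary C6 and secondary C8 hydroxyls without enolising the ketone appreciably.

Step 10
Reactants: 18 benzyl 2-(diethoxyphosphoryl)acetate; 19 (chloromethoxy)triisopropylsilane
Product: 20 benzyl 2-(diethoxyphosphoryl)-3-[(triisopropylsilyl)oxy]propanoate (racemic)
Conditions: NaH, THF, 0 → 25 °C
Reagents that add atoms: none
Why: C-alkylation of the sodium phosphonoacetate by the reactive chloromethyl ether (SN2) installs C13 with its oxygen already silylated; the new centre is uncontrolled and is removed in step 14.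

Step 11
Reactants: 20 benzyl 2-(diethoxyphosphoryl)-3-[(triisopropylsilyl)oxy]propanoate
Product: 21 2-(diethoxyphosphoryl)-3-[(triisopropylsilyl)oxy]propanoic acid (racemic)
Conditions: H2 (1 atm), Pd/C, EtOAc, 25 °C
Reagents that add atoms: none
Why: Hydrogenolysis of the benzyl ester frees the acid under neutral conditions that cannot trigger loss of the β-silyloxy group.

Step 12
Reactants: 17 (3S,5E,9Z)-1,3-dihydroxy-10-iodo-5,9-dimethyldeca-5,9-dien-2-one; 21 2-(diethoxyphosphoryl)-3-[(triisopropylsilyl)oxy]propanoic acid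
Product: 22 (3S,5E,9Z)-3-hydroxy-10-iodo-5,9-dimethyl-2-oxodeca-5,9-dien-1-yl 2-(diethoxyphosphoryl)-3-[(triisopropylsilyl)oxy]propanoate (both epimers at the phosphonate carbon)
Conditions: EDC·HCl, DMAP (cat.), CH2Cl2, −20 °C
Reagents that add atoms: none
Why: Carbodiimide (Steglich) esterification at low temperature acylates the primary C6 hydroxyl far faster than the hindered secondary C8 hydroxyl.

Step 13
Reactants: 22 the C6 phosphonoacetate ester
Product: 23 (3S,5E,9Z)-10-iodo-5,9-dimethyl-2-oxo-3-[(triethylsilyl)oxy]deca-5,9-dien-1-yl 2-(diethoxyphosphoryl)-3-[(triisopropylsilyl)oxy]propanoate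
Conditions: Et3SiOTf, 2,6-lutidine, CH2Cl2, −78 °C
Reagents that add atoms: triethylsilyl trifluoromethanesulfonate, CC[Si](CC)(CC)OS(=O)(=O)C(F)(F)F
Why: Silylation of the C8 hydroxyl with a silyl triflate and a hindered base blocks acyl migration from O6 to O8 and is too weakly basic to enolise the ketone or the phosphonate.

Step 14
Reactants: 23 the silylated keto phosphonate
Product: 24 4-[(1S,3E,7Z)-8-iodo-3,7-dimethyl-1-(triethylsilyloxy)octa-3,7-dien-1-yl]-3-{[(triisopropylsilyl)oxy]methyl}furan-2(5H)-one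
Conditions: LiCl, i-Pr2NEt, MeCN, 0 → 25 °C
Reagents that add atoms: none
Why: Intramolecular Horner–Wadsworth–Emmons olefination (Masamune–Roush conditions) of the C7 ketone closes the butenolide through C7=C11, and the mild amine base should leave C8 unepimerised.

Step 15
Reactants: 24 4-[(1S,3E,7Z)-8-iodo-3,7-dimethyl-1-(triethylsilyloxy)octa-3,7-dien-1-yl]-3-{[(triisopropylsilyl)oxy]methyl}furan-2(5H)-one
Product: 27 (6R,8S)-8-(triethylsilyloxy)-13-[(triisopropylsilyl)oxy]germacra-1(10)E,4Z,7(11)-trien-12,6-olide, via lithium dienolate 25 (not isolated), via zinc dienolate 26 (not isolated)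
Conditions: LiN(SiMe3)2, THF, −78 °C; ZnCl2, −78 → 0 °C; syringe-pump addition to Pd2(dba)3 (5 mol %, zerovalent palladium), P(t-Bu)3 (20 mol %), THF, 40 °C, 0.002 M
Reagents that add atoms: none
Why: Proposed new method: deprotonation at C6 gives the aromatic 2-oxidofuran, which is passed to zinc; oxidative addition of the (Z)-C5–I bond to zerovalent palladium, transmetalation to a C6-bound palladium dienolate and sp2–sp3 reductive elimination from the tri-tert-butylphosphine complex form C5–C6 with retention of the Z geometry, the closest known reaction types being the intermolecular palladium-catalysed γ-arylation of butenolide dienolates and the arylation of zinc ester enolates. The ten-membered ring closes in this reductive elimination, a macrocyclisation at high dilution in which the tethered C6 nucleophile and C5 electrophile meet on palladium. γ-Selectivity is required and is secured because C11 is fully substituted, so α-coupling could only give a congested quaternary, deconjugated lactone. The new stereocentre C6 is controlled by C8: allylic 1,3-strain with the C13 arm holds H-8 in the furan plane, C9 leaves on one face, and the rigid E-configured C9–C10=C1–C2 unit is assumed to bring C5 to the opposite face, which gives (6R). The zinc dienolate is too weakly basic to deprotonate the doubly activated C6–H of 27 or to expel the C13 silyloxy group, so the kinetic configuration should survive. Both alkene geometries are preset in 24, so only the ring closure and the C6 face are decided here.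

Step 16
Reactants: 27 the bis-silylated macrocyclic lactone
Product: 28 (6R,8S)-8,13-dihydroxygermacra-1(10)E,4Z,7(11)-trien-12,6-olide
Conditions: HF·pyridine, pyridine, THF, 0 → 25 °C
Reagents that add atoms: none
Why: Buffered fluoride desilylation removes both silyl ethers under non-basic conditions, so the acidic C6–H is not epimerised.

Step 17
Reactants: 28 (6R,8S)-8,13-dihydroxygermacra-1(10)E,4Z,7(11)-trien-12,6-olide
Product: 29 (6R,8S)-13-acetoxy-8-hydroxygermacra-1(10)E,4Z,7(11)-trien-12,6-olide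
Conditions: Ac2O (1.1 equiv), 2,4,6-collidine, CH2Cl2, −20 → 0 °C
Reagents that add atoms: acetic anhydride, CC(=O)OC(C)=O
Why: Kinetically selective acylation: the unhindered primary C13 hydroxyl is acetylated well before the secondary C8 hydroxyl flanked by the tetrasubstituted alkene.

Step 18
Reactants: 29 (6R,8S)-13-acetoxy-8-hydroxygermacra-1(10)E,4Z,7(11)-trien-12,6-olide
Product: 30 (1R,6R,8S,10R)-13-acetoxy-1,10-epoxy-8-hydroxygermacra-4Z,7(11)-dien-12,6-olide
Conditions: dimethyldioxirane (1.0 equiv), acetone/CH2Cl2, −40 → −20 °C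
Reagents that add atoms: dimethyldioxirane, CC1(C)OO1
Why: Dioxirane epoxidation takes the most electron-rich alkene C1=C10 first (C4=C5 is deactivated by the allylic lactone oxygen, C7=C11 is electron-poor), and attack on the exposed outer face of the E-alkene, as is general for germacra-1(10)-enes, should set C1 (R) and C10 (R).

Step 19
Reactants: 30 (1R,6R,8S,10R)-13-acetoxy-1,10-epoxy-8-hydroxygermacra-4Z,7(11)-dien-12,6-olide
Product: 31 (1R,4R,5S,6S,8S,10R)-13-acetoxy-1,10:4,5-diepoxy-8-hydroxygermacr-7(11)-en-12,6-olide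
Conditions: VO(acac)2 (5 mol %), t-BuOOH, CH2Cl2, 0 → 25 °C
Reagents that add atoms: tert-butyl hydroperoxide, CC(C)(C)OO
Why: Vanadium-catalysed hydroxyl-directed epoxidation of a bishomoallylic alcohol: the C8 vanadate, which sits over the C7-side face of C4=C5, delivers oxygen to that face and so should set C4 (R) and C5 (S), the face an external oxidant would avoid, while the electron-poor C7=C11 alkene stays inert.

Step 20
Reactants: 32 [(2R)-2-methyloxiran-2-yl]methanol
Product: 33 (2S)-2-methyloxirane-2-carboxylic acid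
Conditions: TEMPO (cat.), PhI(OAc)2, MeCN/H2O, 0 → 25 °C; used at once
Reagents that add atoms: water, O
Why: Nitroxyl-catalysed oxidation of the primary alcohol to the acid does not touch the oxirane or the quaternary stereocentre, whose descriptor changes from R to S only through the priority change.

Step 21
Reactants: 31 the diepoxy C8 alcohol; 33 (2S)-2-methyloxirane-2-carboxylic acid
Product: 35 (1R,4R,5S,6S,8S,10R)-13-acetoxy-1,10:4,5-diepoxy-8-{[(2S)-2-methyloxirane-2-carbonyl]oxy}germacr-7(11)-en-12,6-olide (CNP0289810.1), via mixed anhydride 34 (not isolated)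
Conditions: 2,4,6-Cl3C6H2COCl, Et3N, THF, 0 °C; then 31, DMAP, toluene, 25 °C
Reagents that add atoms: none
Why: Yamaguchi esterification activates the epoxy acid as a mixed anhydride that acylates the hindered C8 hydroxyl with retention at C8 under weakly basic conditions that should spare the oxiranes and C6–H.

**Compound list**

1 | 2-(2-bromoethyl)-1,3-dioxolane | BrCCC1OCCO1 | starting material
2 | propyne | CC#C | starting material
3 | [2-(1,3-dioxolan-2-yl)ethyl]magnesium bromide | Br[Mg]CCC1OCCO1 | intermediate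
4 | [(1Z)-4-(1,3-dioxolan-2-yl)-2-methylbut-1-en-1-yl]copper | [Cu]/C=C(/C)CCC1OCCO1 | intermediate
5 | 2-[(3Z)-4-iodo-3-methylbut-3-en-1-yl]-1,3-dioxolane | I/C=C(/C)CCC1OCCO1 | intermediate
6 | (4Z)-5-iodo-4-methylpent-4-enal | O=CCC/C(C)=C\I | intermediate
7 | ethyl 2-(triphenylphosphoranylidene)propanoate | CCOC(=O)C(C)=P(c1ccccc1)(c1ccccc1)c1ccccc1 | starting material
8 | ethyl (2E,6Z)-7-iodo-2,6-dimethylhepta-2,6-dienoate | CCOC(=O)/C(C)=C/CC/C(C)=C\I | intermediate
9 | (2E,6Z)-7-iodo-2,6-dimethylhepta-2,6-dien-1-ol | OC/C(C)=C/CC/C(C)=C\I | intermediate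
10 | (1Z,5E)-7-bromo-1-iodo-2,6-dimethylhepta-1,5-diene | BrC/C(C)=C/CC/C(C)=C\I | intermediate
11 | 2,2-dimethyl-1,3-dioxan-5-one | CC1(C)OCC(=O)CO1 | starting material
12 | (2S)-2-(methoxymethyl)pyrrolidin-1-amine (SAMP) | COC[C@@H]1CCCN1N | starting material
13 | (2S)-N-(2,2-dimethyl-1,3-dioxan-5-ylidene)-2-(methoxymethyl)pyrrolidin-1-amine | COC[C@@H]1CCCN1N=C1COC(C)(C)OC1 | intermediate
14 | lithium azaenolate of 13 | COC[C@@H]1CCCN1N([Li])C1=COC(C)(C)OC1 | intermediate
15 | (2S)-N-{(4S)-4-[(2E,6Z)-7-iodo-2,6-dimethylhepta-2,6-dien-1-yl]-2,2-dimethyl-1,3-dioxan-5-ylidene}-2-(methoxymethyl)pyrrolidin-1-amine (C=N geometry not defined) | COC[C@@H]1CCCN1N=C1COC(C)(C)O[C@H]1C/C(C)=C/CC/C(C)=C\I | intermediate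
16 | (4S)-4-[(2E,6Z)-7-iodo-2,6-dimethylhepta-2,6-dien-1-yl]-2,2-dimethyl-1,3-dioxan-5-one | CC1(C)OCC(=O)[C@H](C/C(C)=C/CC/C(C)=C\I)O1 | intermediate
17 | (3S,5E,9Z)-1,3-dihydroxy-10-iodo-5,9-dimethyldeca-5,9-dien-2-one | OCC(=O)[C@@H](O)C/C(C)=C/CC/C(C)=C\I | intermediate
18 | benzyl 2-(diethoxyphosphoryl)acetate | CCOP(=O)(OCC)CC(=O)OCc1ccccc1 | starting material
19 | (chloromethoxy)triisopropylsilane | ClCO[Si](C(C)C)(C(C)C)C(C)C | starting material
20 | benzyl 2-(diethoxyphosphoryl)-3-[(triisopropylsilyl)oxy]propanoate (racemic) | CCOP(=O)(OCC)C(CO[Si](C(C)C)(C(C)C)C(C)C)C(=O)OCc1ccccc1 | intermediate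
21 | 2-(diethoxyphosphoryl)-3-[(triisopropylsilyl)oxy]propanoic acid (racemic) | CCOP(=O)(OCC)C(CO[Si](C(C)C)(C(C)C)C(C)C)C(=O)O | intermediate
22 | (3S,5E,9Z)-3-hydroxy-10-iodo-5,9-dimethyl-2-oxodeca-5,9-dien-1-yl 2-(diethoxyphosphoryl)-3-[(triisopropylsilyl)oxy]propanoate (epimers at the phosphonate carbon) | CCOP(=O)(OCC)C(CO[Si](C(C)C)(C(C)C)C(C)C)C(=O)OCC(=O)[C@@H](O)C/C(C)=C/CC/C(C)=C\I | intermediate
23 | (3S,5E,9Z)-10-iodo-5,9-dimethyl-2-oxo-3-[(triethylsilyl)oxy]deca-5,9-dien-1-yl 2-(diethoxyphosphoryl)-3-[(triisopropylsilyl)oxy]propanoate | CCOP(=O)(OCC)C(CO[Si](C(C)C)(C(C)C)C(C)C)C(=O)OCC(=O)[C@@H](O[Si](CC)(CC)CC)C/C(C)=C/CC/C(C)=C\I | intermediate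
24 | 4-[(1S,3E,7Z)-8-iodo-3,7-dimethyl-1-(triethylsilyloxy)octa-3,7-dien-1-yl]-3-{[(triisopropylsilyl)oxy]methyl}furan-2(5H)-one | CC(C)[Si](OCC1=C([C@@H](O[Si](CC)(CC)CC)C/C(C)=C/CC/C(C)=C\I)COC1=O)(C(C)C)C(C)C | intermediate
25 | lithium 4-[(1S,3E,7Z)-8-iodo-3,7-dimethyl-1-(triethylsilyloxy)octa-3,7-dien-1-yl]-3-{[(triisopropylsilyl)oxy]methyl}furan-2-olate | [Li]Oc1occ([C@@H](O[Si](CC)(CC)CC)C/C(C)=C/CC/C(C)=C\I)c1CO[Si](C(C)C)(C(C)C)C(C)C | intermediate
26 | chlorozinc furan-2-olate corresponding to 25 | Cl[Zn]Oc1occ([C@@H](O[Si](CC)(CC)CC)C/C(C)=C/CC/C(C)=C\I)c1CO[Si](C(C)C)(C(C)C)C(C)C | intermediate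
27 | (6R,8S)-8-(triethylsilyloxy)-13-[(triisopropylsilyl)oxy]germacra-1(10)E,4Z,7(11)-trien-12,6-olide | CC(C)[Si](OCC1=C2[C@@H](O[Si](CC)(CC)CC)C/C(C)=C/CC/C(C)=C\[C@H]2OC1=O)(C(C)C)C(C)C | intermediate
28 | (6R,8S)-8,13-dihydroxygermacra-1(10)E,4Z,7(11)-trien-12,6-olide | OCC1=C2[C@@H](O)C/C(C)=C/CC/C(C)=C\[C@H]2OC1=O | intermediate
29 | (6R,8S)-13-acetoxy-8-hydroxygermacra-1(10)E,4Z,7(11)-trien-12,6-olide | CC(=O)OCC1=C2[C@@H](O)C/C(C)=C/CC/C(C)=C\[C@H]2OC1=O | intermediate
30 | (1R,6R,8S,10R)-13-acetoxy-1,10-epoxy-8-hydroxygermacra-4Z,7(11)-dien-12,6-olide | CC(=O)OCC1=C2[C@@H](O)C[C@@]3(C)O[C@@H]3CC/C(C)=C\[C@H]2OC1=O | intermediate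
31 | (1R,4R,5S,6S,8S,10R)-13-acetoxy-1,10:4,5-diepoxy-8-hydroxygermacr-7(11)-en-12,6-olide | CC(=O)OCC1=C2[C@@H](O)C[C@@]3(C)O[C@@H]3CC[C@@]3(C)O[C@H]3[C@H]2OC1=O | intermediate
32 | [(2R)-2-methyloxiran-2-yl]methanol | OC[C@]1(C)CO1 | starting material
33 | (2S)-2-methyloxirane-2-carboxylic acid | OC(=O)[C@]1(C)CO1 | intermediate
34 | (2S)-2-methyloxirane-2-carboxylic 2,4,6-trichlorobenzoic anhydride | O=C(OC(=O)[C@]1(C)CO1)c1c(Cl)cc(Cl)cc1Cl | intermediate
35 | (1R,4R,5S,6S,8S,10R)-13-acetoxy-1,10:4,5-diepoxy-8-{[(2S)-2-methyloxirane-2-carbonyl]oxy}germacr-7(11)-en-12,6-olide | CC(=O)OCC1=C2[C@@H](OC(=O)[C@]3(C)CO3)C[C@@]3(C)O[C@@H]3CC[C@@]3(C)O[C@H]3[C@H]2OC1=O | target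

**Count and risks**

Total step count: 21. Longest linear sequence: 17 steps (1–5, 7–9, 12–19, 21), from 1.

Step 15 (the proposed new method). The ring closure may lose to intermolecular coupling or protodeiodination, or C5 may be delivered to the wrong face of C6. The fallback uses known chemistry, sets out from 24 and comes back at 27. Compound 24 is silylated (i-Pr3SiOTf, Et3N) to the 2-(triisopropylsilyloxy)furan F1. One equivalent of mCPBA at −78 °C oxidises only the furan and, after loss of silanol, should give the 5-hydroxybutenolide F2. Me3SiCHN2 in MeOH traps its open form as the (Z)-formyl ester F3. An intramolecular Nozaki–Hiyama–Kishi reaction (CrCl2, NiCl2 cat., DMSO/THF, high dilution) then joins C5 to the C6 aldehyde, and the chromium alkoxide lactonises onto the cis ester to give 27. The C6 epimers would be separated at that point.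

Step 19. Oxygen may be delivered to the wrong face of C4=C5, or the Lewis-acidic catalyst may open the C1/C10 oxirane across the ring. The fallback sets out from 30 and comes back at 31. It replaces hydroxyl delivery by reagent control: Shi epoxidation with the L-sorbose-derived enantiomer of the fructose ketone catalyst and KHSO5 (K2CO3 buffer, MeCN/dimethoxymethane/H2O, 0 °C). Its spiro transition state is expected to select the (4R,5S) face without using the C8 hydroxyl. No further compound is made (F0).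

Step 14. The branched phosphonate anion may add too slowly to the hindered α-silyloxy ketone, so that loss of silanolate from the anion or epimerisation at C8 intervenes. The fallback sets out from 17 and comes back at 24, by aldol addition, lactonisation and dehydration instead of olefination. Compound 17 is bis-silylated (Et3SiCl, imidazole) to the bis(triethylsilyl) ether F4. The lithium enolate (LiN(i-Pr)2, THF, −78 °C) of methyl 3-[(triisopropylsilyl)oxy]propanoate F5, itself made from methyl 3-hydroxypropanoate with i-Pr3SiCl and imidazole, adds to the C7 ketone to give the β-hydroxy ester F6. Pyridinium p-toluenesulfonate in MeOH removes the primary triethylsilyl group, and the freed C6 hydroxyl lactonises to the β-hydroxy lactone F7. Dehydration toward the acidic C11–H (SOCl2, pyridine, 0 °C) gives 24.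

Further compounds

F1 | step 15 | triisopropyl({4-[(1S,3E,7Z)-8-iodo-3,7-dimethyl-1-(triethylsilyloxy)octa-3,7-dien-1-yl]-3-{[(triisopropylsilyl)oxy]methyl}furan-2-yl}oxy)silane | CC(C)[Si](Oc1occ([C@@H](O[Si](CC)(CC)CC)C/C(C)=C/CC/C(C)=C\I)c1CO[Si](C(C)C)(C(C)C)C(C)C)(C(C)C)C(C)C
F2 | step 15 | 5-hydroxy-4-[(1S,3E,7Z)-8-iodo-3,7-dimethyl-1-(triethylsilyloxy)octa-3,7-dien-1-yl]-3-{[(triisopropylsilyl)oxy]methyl}furan-2(5H)-one (both C5 epimers) | CC(C)[Si](OCC1=C([C@@H](O[Si](CC)(CC)CC)C/C(C)=C/CC/C(C)=C\I)C(O)OC1=O)(C(C)C)C(C)C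
F3 | step 15 | methyl (2Z,4S,6E,10Z)-3-formyl-11-iodo-6,10-dimethyl-4-[(triethylsilyl)oxy]-2-{[(triisopropylsilyl)oxy]methyl}undeca-2,6,10-trienoate | COC(=O)/C(CO[Si](C(C)C)(C(C)C)C(C)C)=C(\C=O)[C@@H](O[Si](CC)(CC)CC)C/C(C)=C/CC/C(C)=C\I
F0 | step 19 | none | none
F4 | step 14 | (3S,5E,9Z)-10-iodo-5,9-dimethyl-1,3-bis[(triethylsilyl)oxy]deca-5,9-dien-2-one | CC[Si](CC)(CC)OCC(=O)[C@@H](O[Si](CC)(CC)CC)C/C(C)=C/CC/C(C)=C\I
F5 | step 14 | methyl 3-[(triisopropylsilyl)oxy]propanoate | COC(=O)CCO[Si](C(C)C)(C(C)C)C(C)C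
F6 | step 14 | methyl (4S,6E,10Z)-3-hydroxy-11-iodo-6,10-dimethyl-4-[(triethylsilyl)oxy]-3-{[(triethylsilyl)oxy]methyl}-2-{[(triisopropylsilyl)oxy]methyl}undeca-6,10-dienoate (mixture at C2 and C3) | COC(=O)C(CO[Si](C(C)C)(C(C)C)C(C)C)C(O)(CO[Si](CC)(CC)CC)[C@@H](O[Si](CC)(CC)CC)C/C(C)=C/CC/C(C)=C\I
F7 | step 14 | 4-hydroxy-4-[(1S,3E,7Z)-8-iodo-3,7-dimethyl-1-(triethylsilyloxy)octa-3,7-dien-1-yl]-3-{[(triisopropylsilyl)oxy]methyl}oxolan-2-one (mixture at C3 and C4) | O=C1OCC(O)([C@@H](O[Si](CC)(CC)CC)C/C(C)=C/CC/C(C)=C\I)C1CO[Si](C(C)C)(C(C)C)C(C)C
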